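**Plan**

- Retrosynthesis: the two ester C–O bonds (C10 angelate, C6 4-hydroxybenzoate) are cut first, then the ring bonds C9–C10 and C6–C7, then C4–isopropyl, C5–C6 and the C1–C10 bond on the cyclopentane.
- Enabling feature: the oxygen-bearing carbons C6 and C10 are 1,4-related through the cyclopentane carbons C5 and C1 and flank the three-carbon unit C7–C8(CH3)–C9. The seven-membered ring (C1, C5–C10) is therefore a trans-1,2-diformylcyclopentane joined to a 2-methylenepropane-1,3-diyl unit.
- Forward: the cyclopentane (C1–C5) is made first from 3-methylcyclopentenone and taken to dialdehyde 13. The seven-membered ring is then closed in one operation by a double allylsilane addition of 16. Redox adjustment and two acylations finish the target.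
- Stereochemistry: C1 comes from a catalyst-controlled conjugate addition, C5 from enolate alkylation anti to the silylvinyl group, and C4 from organocerium addition anti to the C5 arm. C6 comes from a C4-hydroxyl-directed reduction and C10 from a Luche reduction anti to the C1 methyl. The Z alkene is carried in with angelic acid.

Key step: step 9

Remark: bicyclic compounds carry daucane numbering (C1 methyl-bearing fusion carbon, C2/C3 ring CH2, C4 isopropyl carbinol, C5 fusion CH, C6–C10 the other seven-ring carbons, C14 on C8). Benzyl chloromethyl ether, 4-acetoxybenzoyl chloride, angelic acid and the chiral imidazolinium carbene precursor are taken as purchased.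

**Route**

Step 1
Reactants: 1 3-methylcyclopent-2-en-1-one; 2 (trimethylsilyl)acetylene
Product: 6 (2S,3S)-2-[(benzyloxy)methyl]-3-methyl-3-[1-(trimethylsilyl)ethenyl]cyclopentan-1-one, via vinylalane 3 (not isolated), via aluminium enolate 4 (not isolated), via lithium aluminate enolate 5 (not isolated)
Conditions: 2, iBu2AlH, hexanes/THF, 55 °C; then 1, CuCl2·2H2O (5 mol %), chiral sulfonate-bearing imidazolinium salt (NHC precursor, 5 mol %, antipode giving 3S), THF, −78 → −15 °C; then MeLi, DMPU, −78 °C; BnOCH2Cl, −78 → 0 °C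
Reagents that add atoms: benzyl chloromethyl ether, ClCOCc1ccccc1
Why: syn-hydroalumination puts aluminium on the silicon-bearing carbon, the NHC–copper-catalysed enantioselective conjugate addition of such silyl-substituted vinylalanes to β-substituted cyclopentenones sets the quaternary C1 under catalyst control, and the regiodefined enolate (activated as its aluminate) should be alkylated anti to the bulky silylvinyl group, which places the C5 arm trans to the future C10 carbon.

Step 2
Reactants: 6 (2S,3S)-2-[(benzyloxy)methyl]-3-methyl-3-[1-(trimethylsilyl)ethenyl]cyclopentan-1-one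
Product: 7 (2S,3R)-2-[(benzyloxy)methyl]-3-ethenyl-3-methylcyclopentan-1-one
Conditions: CF3CO2H, CH2Cl2, 0 °C → rt, short reaction time
Reagents that add atoms: none
Why: ipso-protodesilylation of a vinylsilane (protonation at the silicon-bearing carbon, loss of silicon from the β-silyl cation) is established for β-(1-silylvinyl) ketones; the benzyl ether is inert and brief exposure at low temperature should keep the hindered C5–H from enolising.

Step 3
Reactants: 7 (2S,3R)-2-[(benzyloxy)methyl]-3-ethenyl-3-methylcyclopentan-1-one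
Product: 8 (1R,2S,3R)-2-[(benzyloxy)methyl]-3-ethenyl-3-methyl-1-(propan-2-yl)cyclopentan-1-ol
Conditions: iPrMgCl, anhydrous CeCl3, THF, −78 → 0 °C
Reagents that add atoms: isopropylmagnesium chloride, CC(C)[Mg]Cl
Why: organocerium 1,2-addition suppresses enolisation and β-hydride reduction of the hindered ketone, and the nucleophile should enter anti to the C5 benzyloxymethyl arm and the pseudoaxial C1 methyl, so that the new C4 hydroxyl is cis to C6.

Step 4
Reactants: 8 (1R,2S,3R)-2-[(benzyloxy)methyl]-3-ethenyl-3-methyl-1-(propan-2-yl)cyclopentan-1-ol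
Product: 9 {[(1R,2S,3R)-2-[(benzyloxy)methyl]-3-ethenyl-3-methyl-1-(propan-2-yl)cyclopentyl]oxy}triethylsilane
Conditions: Et3SiOTf, 2,6-lutidine, CH2Cl2, −78 → 0 °C
Reagents that add atoms: triethylsilyl trifluoromethanesulfonate, CC[Si](CC)(CC)OS(=O)(=O)C(F)(F)F
Why: silyl triflate with 2,6-lutidine is the standard silylation of a hindered tertiary alcohol, and the triethylsilyl ether blocks retro-aldol cleavage and Lewis-acid binding at C4 once C6 is an aldehyde.

Step 5
Reactants: 9 {[(1R,2S,3R)-2-[(benzyloxy)methyl]-3-ethenyl-3-methyl-1-(propan-2-yl)cyclopentyl]oxy}triethylsilane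
Product: 11 [(1S,2S,3R)-2-[(benzyloxy)methyl]-1-methyl-3-(propan-2-yl)-3-[(triethylsilyl)oxy]cyclopentyl]methanol, via ozonide 10 (not isolated)
Conditions: O3, CH2Cl2, −78 °C (to first blue tint); then NaBH4, MeOH, −78 °C → rt
Reagents that add atoms: ozone, [O-][O+]=O
Why: ozonolysis with reductive borohydride work-up turns the vinyl group into the C10 hydroxymethyl group; the terminal alkene reacts far faster than the benzyl ether and the silyl ether is inert.

Step 6
Reactants: 11 [(1S,2S,3R)-2-[(benzyloxy)methyl]-1-methyl-3-(propan-2-yl)-3-[(triethylsilyl)oxy]cyclopentyl]methanol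
Product: 12 [(1S,2S,3R)-1-methyl-3-(propan-2-yl)-3-[(triethylsilyl)oxy]cyclopentane-1,2-diyl]dimethanol
Conditions: H2 (1 atm), Pd/C, EtOAc, rt
Reagents that add atoms: none
Why: hydrogenolysis of the benzyl ether over palladium in an aprotic solvent leaves the tertiary silyl ether intact, and no alkene remains to be reduced.

Step 7
Reactants: 12 [(1S,2S,3R)-1-methyl-3-(propan-2-yl)-3-[(triethylsilyl)oxy]cyclopentane-1,2-diyl]dimethanol
Product: 13 (1S,2R,3R)-1-methyl-3-(propan-2-yl)-3-[(triethylsilyl)oxy]cyclopentane-1,2-dicarbaldehyde (formyl groups trans)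
Conditions: (COCl)2, DMSO, CH2Cl2, −78 °C; then iPr2NEt, −78 → −30 °C; used crude
Reagents that add atoms: none
Why: in the Swern oxidation both primary alcohols are converted into alkoxysulfonium ions before any carbonyl group exists, so the 1,4-diol should give the dialdehyde and not a lactol or lactone, and a hindered amine at low temperature should spare the C5 stereocentre.

Step 8
Reactants: 14 3-chloro-2-(chloromethyl)prop-1-ene
Product: 16 2-methylidene-1,3-bis(trimethylsilyl)propane, via monosilyl allylic chloride 15 (not isolated)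
Conditions: Mg turnings, Me3SiCl, THF, reflux
Reagents that add atoms: chlorotrimethylsilane, C[Si](C)(C)Cl
Why: in situ Grignard (Barbier-type) silylation of an allylic chloride, applied at both termini, is the standard way to this bifunctional allylsilane.

Step 9
Reactants: 13 (1S,2R,3R)-1-methyl-3-(propan-2-yl)-3-[(triethylsilyl)oxy]cyclopentane-1,2-dicarbaldehyde; 16 2-methylidene-1,3-bis(trimethylsilyl)propane
Product: 18 (1S,4R,5S)-4-O-(triethylsilyl)dauc-8(14)-ene-4,6,10-triol as a mixture of C6/C10 carbinol epimers, via C6 mono-adduct 17 (not isolated)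
Conditions: BF3·OEt2 (2.2 equiv), CH2Cl2 (0.01 M), −78 °C, slow addition of 16 (1.05 equiv); aq. NaHCO3
Reagents that add atoms: none
Why: BF3 activates the more accessible C6 aldehyde, the terminal CH2 of 16 attacks it in an SE2′ fashion (C6–C7 bond) with loss of one Me3Si group, and the 2-substituted allylsilane thus regenerated in 17 attacks the BF3-bound C10 aldehyde intramolecularly (C9–C10 bond), the second silyl group leaving so that the alkene is fixed exocyclic at C8. The closest known reaction type is the Hosomi–Sakurai allylation used twice, as in the [3+4] annulation of 1,4-dicarbonyl compounds with bifunctional 2-(silylmethyl)allyl reagents. The seven-membered ring closes in the second addition, exo with respect to the carbonyl group (7-exo-trig) and with the allylsilane C8=C9 bond inside the forming ring. The new C6 and C10 carbinol centres are not controlled by any element and need not be, because both are oxidised in step 11, while C1, C4 and C5 pass through unchanged and fix the trans ring fusion. The step needs ring closure to outrun a second intermolecular allylation and oxygen-bridged acetal formation: the neopentyl C10 aldehyde is slow towards an external nucleophile, high dilution with one equivalent of 16 favours the tethered attack, and the trans formyl groups would have to form a strained trans-fused bicyclo[3.3.0] lactol or oxocarbenium ion to bridge. Because 16 is symmetrical, the order in which the two aldehydes react does not change the product.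

Step 10
Reactants: 18 (1S,4R,5S)-4-O-(triethylsilyl)dauc-8(14)-ene-4,6,10-triol
Product: 19 (1S,4R,5S)-dauc-8(14)-ene-4,6,10-triol (C6/C10 epimers)
Conditions: HF·pyridine, pyridine, THF, 0 °C → rt
Reagents that add atoms: none
Why: buffered fluoride cleavage of the tertiary triethylsilyl ether frees the C4 hydroxyl needed as a directing group, at a stage where the molecule carries only alcohols and an unactivated 1,1-disubstituted alkene.

Step 11
Reactants: 19 (1S,4R,5S)-dauc-8(14)-ene-4,6,10-triol
Product: 20 (1S,4R,5R)-4-hydroxydauc-8(14)-ene-6,10-dione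
Conditions: Dess–Martin periodinane, NaHCO3, CH2Cl2, 0 °C → rt; used crude
Reagents that add atoms: none
Why: Dess–Martin oxidation converts both secondary carbinols into ketones (erasing the two uncontrolled centres of step 9) and cannot touch the tertiary C4 alcohol, and the bicarbonate buffer should keep the β,γ-unsaturated ketones and the C5–H from isomerising.

Step 12
Reactants: 20 (1S,4R,5R)-4-hydroxydauc-8(14)-ene-6,10-dione
Product: 21 (1S,4R,5S,6S)-4,6-dihydroxydauc-8(14)-en-10-one
Conditions: Me4NBH(OAc)3, MeCN/AcOH, −30 → −20 °C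
Reagents that add atoms: none
Why: in the Evans–Saksena reduction the C4 hydroxyl exchanges onto boron and delivers hydride to the C6 carbonyl through a six-membered transition state from the C4–O side, which gives the anti 1,3-diol (6S, C6–O trans to C4–O), while the C10 ketone has no β-hydroxyl and is not reduced by this reagent.

Step 13
Reactants: 21 (1S,4R,5S,6S)-4,6-dihydroxydauc-8(14)-en-10-one
Product: 22 (1S,4R,5S,6S)-4,6-dihydroxydauc-8-en-10-one
Conditions: DBU (0.5 equiv), CH2Cl2, rt
Reagents that add atoms: none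
Why: base-mediated isomerisation of a β,γ-unsaturated ketone through the C9 dienolate moves the exocyclic alkene into conjugation, and with C6 already a carbinol the C10 carbonyl is the only one left, so the alkene can only settle at C8=C9.

Step 14
Reactants: 22 (1S,4R,5S,6S)-4,6-dihydroxydauc-8-en-10-one; 23 4-acetoxybenzoyl chloride
Product: 24 (1S,4R,5S,6S)-6-[(4-acetoxybenzoyl)oxy]-4-hydroxydauc-8-en-10-one
Conditions: Et3N, DMAP (cat.), CH2Cl2, 0 °C → rt
Reagents that add atoms: none
Why: DMAP-catalysed acylation by the acid chloride takes place at the only secondary hydroxyl (C6), the tertiary C4 alcohol being too hindered and C10 still being a ketone.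

Step 15
Reactants: 24 (1S,4R,5S,6S)-6-[(4-acetoxybenzoyl)oxy]-4-hydroxydauc-8-en-10-one
Product: 25 (1S,4R,5S,6S,10S)-6-[(4-acetoxybenzoyl)oxy]dauc-8-ene-4,10-diol
Conditions: NaBH4, CeCl3·7H2O, MeOH, −78 °C; quench cold with aq. NH4Cl
Reagents that add atoms: none
Why: the Luche reduction gives 1,2-reduction of the enone, and hydride should attack C10 from the face opposite the adjacent axial C1 methyl, giving the 10S alcohol with its hydroxyl cis to that methyl; both aryl esters should survive the short low-temperature exposure.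

Step 16
Reactants: 25 (1S,4R,5S,6S,10S)-6-[(4-acetoxybenzoyl)oxy]dauc-8-ene-4,10-diol; 26 angelic acid [(Z)-2-methylbut-2-enoic acid]
Product: 28 (1S,4R,5S,6S,10S)-6-[(4-acetoxybenzoyl)oxy]-10-(angeloyloxy)dauc-8-en-4-ol, via mixed anhydride 27 (not isolated)
Conditions: 26, 2,4,6-Cl3C6H2COCl, Et3N, toluene, rt; then 25, 75 °C
Reagents that add atoms: none
Why: Yamaguchi-type esterification through the mixed 2,4,6-trichlorobenzoic anhydride without a nucleophilic catalyst is the established way to acylate hindered secondary alcohols with angelic acid without Z-to-E isomerisation, and the tertiary C4 hydroxyl does not react.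

Step 17
Reactants: 28 (1S,4R,5S,6S,10S)-6-[(4-acetoxybenzoyl)oxy]-10-(angeloyloxy)dauc-8-en-4-ol
Product: 29 (1S,4R,5S,6S,10S)-10-(angeloyloxy)-6-[(4-hydroxybenzoyl)oxy]dauc-8-en-4-ol (CNP0273650.10)
Conditions: pyrrolidine (3 equiv), CH2Cl2, 0 °C → rt
Reagents that add atoms: none
Why: aminolysis of a phenyl acetate by a secondary amine is much faster than attack on the two alkyl esters, so the phenol should be released without touching the benzoate or the geometry of the angelate.

**Compound list**

1 | 3-methylcyclopent-2-en-1-one | CC1=CC(=O)CC1 | starting material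
2 | (trimethylsilyl)acetylene | C#C[Si](C)(C)C | starting material
3 | diisobutyl[1-(trimethylsilyl)ethenyl]alumane (vinylalane) | C=C([Si](C)(C)C)[Al](CC(C)C)CC(C)C | intermediate
4 | diisobutylaluminium (S)-3-methyl-3-[1-(trimethylsilyl)ethenyl]cyclopent-1-en-1-olate | CC(C)C[Al](CC(C)C)OC1=C[C@](C(=C)[Si](C)(C)C)(C)CC1 | intermediate
5 | lithium methyl(diisobutyl)aluminate of enolate 4 | [Li+].C[Al-](CC(C)C)(CC(C)C)OC1=C[C@](C(=C)[Si](C)(C)C)(C)CC1 | intermediate
6 | (2S,3S)-2-[(benzyloxy)methyl]-3-methyl-3-[1-(trimethylsilyl)ethenyl]cyclopentan-1-one | c1ccccc1COC[C@@H]2[C@](C(=C)[Si](C)(C)C)(C)CCC2=O | intermediate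
7 | (2S,3R)-2-[(benzyloxy)methyl]-3-ethenyl-3-methylcyclopentan-1-one | c1ccccc1COC[C@@H]2[C@](C=C)(C)CCC2=O | intermediate
8 | (1R,2S,3R)-2-[(benzyloxy)methyl]-3-ethenyl-3-methyl-1-(propan-2-yl)cyclopentan-1-ol | c1ccccc1COC[C@@H]2[C@](C=C)(C)CC[C@@]2(O)C(C)C | intermediate
9 | {[(1R,2S,3R)-2-[(benzyloxy)methyl]-3-ethenyl-3-methyl-1-(propan-2-yl)cyclopentyl]oxy}triethylsilane | c1ccccc1COC[C@@H]2[C@](C=C)(C)CC[C@@]2(O[Si](CC)(CC)CC)C(C)C | intermediate
10 | ozonide of 9: 3-{(1S,2S,3R)-2-[(benzyloxy)methyl]-1-methyl-3-(propan-2-yl)-3-[(triethylsilyl)oxy]cyclopentyl}-1,2,4-trioxolane | c1ccccc1COC[C@@H]2[C@](C3OCOO3)(C)CC[C@@]2(O[Si](CC)(CC)CC)C(C)C | intermediate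
11 | [(1S,2S,3R)-2-[(benzyloxy)methyl]-1-methyl-3-(propan-2-yl)-3-[(triethylsilyl)oxy]cyclopentyl]methanol | c1ccccc1COC[C@@H]2[C@](CO)(C)CC[C@@]2(O[Si](CC)(CC)CC)C(C)C | intermediate
12 | [(1S,2S,3R)-1-methyl-3-(propan-2-yl)-3-[(triethylsilyl)oxy]cyclopentane-1,2-diyl]dimethanol | OC[C@@H]1[C@](CO)(C)CC[C@@]1(O[Si](CC)(CC)CC)C(C)C | intermediate
13 | (1S,2R,3R)-1-methyl-3-(propan-2-yl)-3-[(triethylsilyl)oxy]cyclopentane-1,2-dicarbaldehyde | O=C[C@@H]1[C@](C=O)(C)CC[C@@]1(O[Si](CC)(CC)CC)C(C)C | intermediate
14 | 3-chloro-2-(chloromethyl)prop-1-ene | ClCC(=C)CCl | starting material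
15 | [2-(chloromethyl)prop-2-en-1-yl]trimethylsilane | C=C(CCl)C[Si](C)(C)C | intermediate
16 | 2-methylidene-1,3-bis(trimethylsilyl)propane | C=C(C[Si](C)(C)C)C[Si](C)(C)C | intermediate
17 | C6 mono-adduct: difluoroboryl ether of (1S,2S,3R)-2-{1-hydroxy-3-[(trimethylsilyl)methyl]but-3-en-1-yl}-1-methyl-3-(propan-2-yl)-3-[(triethylsilyl)oxy]cyclopentane-1-carbaldehyde | C=C(C[Si](C)(C)C)CC(OB(F)F)[C@@H]1[C@](C=O)(C)CC[C@@]1(O[Si](CC)(CC)CC)C(C)C | intermediate
18 | (1S,4R,5S)-4-O-(triethylsilyl)dauc-8(14)-ene-4,6,10-triol (trans-fused; C6/C10 epimers) | OC1CC(=C)CC(O)[C@@H]2[C@]1(C)CC[C@@]2(O[Si](CC)(CC)CC)C(C)C | intermediate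
19 | (1S,4R,5S)-dauc-8(14)-ene-4,6,10-triol (C6/C10 epimers) | OC1CC(=C)CC(O)[C@@H]2[C@]1(C)CC[C@@]2(O)C(C)C | intermediate
20 | (1S,4R,5R)-4-hydroxydauc-8(14)-ene-6,10-dione | O=C1CC(=C)CC(=O)[C@@H]2[C@]1(C)CC[C@@]2(O)C(C)C | intermediate
21 | (1S,4R,5S,6S)-4,6-dihydroxydauc-8(14)-en-10-one | O=C1CC(=C)C[C@H](O)[C@@H]2[C@]1(C)CC[C@@]2(O)C(C)C | intermediate
22 | (1S,4R,5S,6S)-4,6-dihydroxydauc-8-en-10-one | O=C1C=C(C)C[C@H](O)[C@@H]2[C@]1(C)CC[C@@]2(O)C(C)C | intermediate
23 | 4-acetoxybenzoyl chloride | CC(=O)Oc1ccc(cc1)C(=O)Cl | starting material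
24 | (1S,4R,5S,6S)-6-[(4-acetoxybenzoyl)oxy]-4-hydroxydauc-8-en-10-one | O=C1C=C(C)C[C@H](OC(=O)c3ccc(OC(C)=O)cc3)[C@@H]2[C@]1(C)CC[C@@]2(O)C(C)C | intermediate
25 | (1S,4R,5S,6S,10S)-6-[(4-acetoxybenzoyl)oxy]dauc-8-ene-4,10-diol | O[C@H]1C=C(C)C[C@H](OC(=O)c3ccc(OC(C)=O)cc3)[C@@H]2[C@]1(C)CC[C@@]2(O)C(C)C | intermediate
26 | angelic acid, (Z)-2-methylbut-2-enoic acid | C/C=C(/C)C(=O)O | starting material
27 | angelic 2,4,6-trichlorobenzoic anhydride | C/C=C(/C)C(=O)OC(=O)c1c(Cl)cc(Cl)cc1Cl | intermediate
28 | (1S,4R,5S,6S,10S)-6-[(4-acetoxybenzoyl)oxy]-10-(angeloyloxy)dauc-8-en-4-ol | C/C=C(/C)C(=O)O[C@H]1C=C(C)C[C@H](OC(=O)c3ccc(OC(C)=O)cc3)[C@@H]2[C@]1(C)CC[C@@]2(O)C(C)C | intermediate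
29 | (1S,4R,5S,6S,10S)-10-(angeloyloxy)-6-[(4-hydroxybenzoyl)oxy]dauc-8-en-4-ol (CNP0273650.10) | C/C=C(/C)C(=O)O[C@H]1C=C(C)C[C@H](OC(=O)c2ccc(O)cc2)[C@@H]2[C@]1(C)CC[C@@]2(O)C(C)C | target

**Step count and risks**

Total steps: 17. Longest linear sequence: 16 (steps 1–7 and 9–17; step 8 is a one-step branch).

Steps most likely to fail:

Step 9. Ring closure may lose to a second intermolecular allylation or to oligomerisation. The intermediate allylsilane may be protodesilylated before it cyclises, and the Lewis acid may strip the silyl ether or trigger β-elimination at C4/C5.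
Fallback from 13 to 18: 13 is treated with one equivalent of the monosilane 15 and BF3·OEt2 at −78 °C. This single Hosomi–Sakurai allylation at the more accessible C6 aldehyde should give (1S,2S,3R)-2-[3-(chloromethyl)-1-hydroxybut-3-en-1-yl]-1-methyl-3-(propan-2-yl)-3-[(triethylsilyl)oxy]cyclopentane-1-carbaldehyde F1. CrCl2 in THF then turns the allylic chloride into an allylchromium species that adds to the C10 aldehyde within the molecule (Nozaki–Hiyama allylation). This forms the same C9–C10 bond under neutral conditions and leads to 18.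

Step 1. Alkylation of the hindered aluminate enolate next to the new quaternary centre may be slow or may go at oxygen, so that protonated or O-alkylated material is returned.
Fallback from 1 and 2 to 6: the conjugate addition is run as before, but enolate 4 is trapped with Et3SiOTf to give (S)-triethyl({3-methyl-3-[1-(trimethylsilyl)ethenyl]cyclopent-1-en-1-yl}oxy)silane F2, which is isolated. Yb(OTf)3-catalysed hydroxymethylation with aqueous formaldehyde in THF (a Mukaiyama-type aldol with the smallest electrophile) should give (2S,3S)-2-(hydroxymethyl)-3-methyl-3-[1-(trimethylsilyl)ethenyl]cyclopentan-1-one F3. Acid-catalysed benzylation with benzyl 2,2,2-trichloroacetimidate and catalytic TfOH leads to 6.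

Step 2. Acid-catalysed enolisation may epimerise C5 or eliminate benzyl alcohol. Once silicon is gone, the methyl and vinyl groups on C1 are of similar size, so a lost C5 configuration cannot be recovered by equilibration.
Fallback from 6 to 7: ipso-iododesilylation of 6 with N-iodosuccinimide in MeCN at 0 °C, without acid or base, should give (2S,3S)-2-[(benzyloxy)methyl]-3-(1-iodoethenyl)-3-methylcyclopentan-1-one F4. Pd(PPh3)4-catalysed reduction of the vinyl iodide with Bu3SnH in THF at room temperature leads to 7.

Further compounds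
F1 | step 9 | (1S,2S,3R)-2-[3-(chloromethyl)-1-hydroxybut-3-en-1-yl]-1-methyl-3-(propan-2-yl)-3-[(triethylsilyl)oxy]cyclopentane-1-carbaldehyde | C=C(CCl)CC(O)[C@@H]1[C@](C=O)(C)CC[C@@]1(O[Si](CC)(CC)CC)C(C)C
F2 | step 1 | (S)-triethyl({3-methyl-3-[1-(trimethylsilyl)ethenyl]cyclopent-1-en-1-yl}oxy)silane | CC[Si](CC)(CC)OC1=C[C@](C(=C)[Si](C)(C)C)(C)CC1
F3 | step 1 | (2S,3S)-2-(hydroxymethyl)-3-methyl-3-[1-(trimethylsilyl)ethenyl]cyclopentan-1-one | OC[C@@H]1[C@](C(=C)[Si](C)(C)C)(C)CCC1=O
F4 | step 2 | (2S,3S)-2-[(benzyloxy)methyl]-3-(1-iodoethenyl)-3-methylcyclopentan-1-one | c1ccccc1COC[C@@H]2[C@](C(I)=C)(C)CCC2=O
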